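Readings and results are simulated for an exercise; noise was put on by code.

Complex with one exchanged is the middle stage of a flask in which starting complex trades leaving ligand for incoming ligand twice, so we compare how long it lives with how long we may wait.

| flask | starting complex | incoming ligand | leaving ligand | remark | time |
|---|---|---|---|---|---|
| teal | 0.25 M | 1.5 M | 1 M | run made earlier |  |
| red | 0.38 M | 1.5 M | 1 M | run made earlier |  |
| flask | 0.50 M | 1.50 M | 1.00 M |  | 15 min |

- teal (time / min: complex with one exchanged / %, complex with two exchanged / %): 2.00: 14.4, 4.7; 2.50: 17.5, 4.2; 4.00: 19.4, 8.6; 5.00: 21.4, 12.5; 6.00: 20.5, 14.8; 8.00: 23.5, 22.1; 12.0: 21.2, 32.1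
- red (time / min: complex with one exchanged / %, complex with two exchanged / %): 2.00: 14.7, 3.6; 2.50: 16.6, 3.9; 4.00: 20.1, 8.2; 5.00: 20.9, 10.6; 6.00: 21.9, 15.3; 8.00: 19.6, 19.4; 12.0: 19.8, 28.2

(each reading ± 1 percentage point)

1. time up to 15 min at which complex with one exchanged stands highest
2. the amount of complex with one exchanged, in percent of the starting complex charged, at that time



We read its lifetime from the red run, which with 0.38 M of starting complex stands nearer to the 0.50 M of the flask than the teal run with 0.25 M. From 6.00 min to 12.0 min, complex with two exchanged climbs 13 percentage points while complex with one exchanged reads 19.8% at the end of that stretch. Dividing gives 9.21 min: this is the drain time, the standing amount over the rate of passing on, a pseudo-first-order lifetime, and it carries the scatter of the readings. The teal run reads 7.35 min. The red value is shorter than the 15 min allowed, so we expect the peak inside the window, not at its end.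

The forecast puts the peak at 7.5 min with 20.5%, “a slightly lower, slightly later, flat maximum”.

The flask peaks at 7.45 min with 20.4%, and at 15.0 min it still holds 18.1%. Reckoned the same way from the best time to the end, with the amount at the end of that stretch, its complex with two exchanged gives a drain time of 8.75 min, shorter than the 15 min allowed.

    leaving ligand → by-product carried off (k = 0.00230 s⁻¹)
    complex with one exchanged + incoming ligand ⇌ leaving ligand + complex with two exchanged (K = 1.90, k = 0.00210 M⁻¹ s⁻¹)
    starting complex + incoming ligand ⇌ leaving ligand + complex with one exchanged (K = 0.420, k = 0.00130 M⁻¹ s⁻¹)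
    complex with one exchanged → side product (k = 7.10 × 10⁻⁴ s⁻¹)

If the drain rate goes with incoming ligand, the neighbour flask with 0.38 M of it has a drain time of 36.4 min, longer than the 15 min allowed, so we expect its best at the end. Computed, its best is 12.5% and its end value 12.5%.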